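The dearomatised ring (C1 ketone, C2 hexanoyl carbon, C3 enol, quaternary C4, C5 enol, C6 arylmethyl carbon) is a cyclohexane-1,3,5-trione in disguise: C5 sits at the carboxylic acid level next to the quaternary stereocentre, and C6 lies between two carbonyls. The C5–C6 bond is therefore closed by a Dieckmann-type Claisen condensation, in which the acetyl methyl group of an open-chain triketo ester attacks the ester on the quaternary carbon. The precursor is an acyclic 4-acetyl-3,5-dioxodecanoate whose stereocentre is set earlier by phase-transfer prenylation of a mixed methylmalonate; its hexanoyl group keeps the new trione chiral. A quinone methide coupling at C6 then adds the aromatic half.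

Key step: step 6

Assumption: the (S,S) antipode of the phase-transfer catalyst is taken to give the (S)-diester (if the sense of induction proves opposite, the (R,R) antipode is used and nothing else changes), and enolisable polyketones are written as one tautomer.

Step 1
Reactants: 1 2,2,5-trimethyl-1,3-dioxane-4,6-dione (cyclic isopropylidene ester of methylmalonic acid)
Product: 2 3-(tert-butoxy)-2-methyl-3-oxopropanoic acid
Conditions: t-BuOH, reflux
Reagents that add atoms: tert-butanol, CC(C)(C)O
Why: Alcoholysis of the cyclic acylal by tert-butanol should open the ring to the malonic half ester with loss of acetone; the α-centre is labile and left undefined.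

Step 2
Reactants: 2 3-(tert-butoxy)-2-methyl-3-oxopropanoic acid; 3 2,2-diphenylethanol
Product: 4 1-tert-butyl 3-(2,2-diphenylethyl) 2-methylpropanedioate (racemic)
Conditions: EDC·HCl, DMAP (cat.), CH2Cl2, 0 °C → rt
Reagents that add atoms: none
Why: Steglich esterification, in which the carbodiimide activates the acid and DMAP transfers the acyl group to the primary alcohol while the tert-butyl ester is untouched.

Step 3
Reactants: 4 1-tert-butyl 3-(2,2-diphenylethyl) 2-methylpropanedioate; 5 1-bromo-3-methylbut-2-ene (prenyl bromide)
Product: 6 1-tert-butyl 3-(2,2-diphenylethyl) (2S)-2-methyl-2-(3-methylbut-2-en-1-yl)propanedioate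
Conditions: (S,S)-3,4,5-trifluorophenyl-NAS bromide [(11bS,11'bS)-2,6-bis(3,4,5-trifluorophenyl)-3,3',5,5'-tetrahydro-4,4'-spirobi[dinaphtho[2,1-c:1',2'-e]azepin]-4-ium bromide] (5 mol%), 50% aq. KOH, toluene, −40 °C
Reagents that add atoms: none
Why: Asymmetric phase-transfer alkylation, in which the malonate enolate is paired with the C2-symmetric quaternary ammonium cation, the large size difference between the tert-butyl and 2,2-diphenylethyl esters fixes the enolate orientation, and SN2 attack on the primary allylic bromide from the open face should set the quaternary stereocentre as (S).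

Step 4
Reactants: 6 1-tert-butyl 3-(2,2-diphenylethyl) (2S)-2-methyl-2-(3-methylbut-2-en-1-yl)propanedioate
Product: 7 (2R)-2-[(2,2-diphenylethoxy)carbonyl]-2,5-dimethylhex-4-enoic acid
Conditions: TMSOTf, 2,6-lutidine, CH2Cl2, 0 °C; then aq. citric acid
Reagents that add atoms: none
Why: Silyl triflate-mediated cleavage of the tert-butyl ester (O-silylation, loss of the tert-butyl cation as isobutene, hydrolysis of the silyl ester on work-up) under buffered non-protic conditions should spare the primary ester, the acid-sensitive prenyl alkene and the non-enolisable quaternary centre.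

Step 5
Reactants: 7 (2R)-2-[(2,2-diphenylethoxy)carbonyl]-2,5-dimethylhex-4-enoic acid; 8 nonane-2,4-dione
Product: 10 2,2-diphenylethyl (2R)-4-acetyl-2-methyl-2-(3-methylbut-2-en-1-yl)-3,5-dioxodecanoate, via acid chloride 9 (not isolated)
Conditions: 1-chloro-N,N,2-trimethylprop-1-en-1-amine, CH2Cl2, 0 °C → rt; then 8, MgCl2, pyridine, CH2Cl2, 0 °C → rt; aq. citric acid work-up
Reagents that add atoms: none
Why: The α-chloroenamine makes the acid chloride under neutral conditions (no HCl to add to the prenyl alkene), and the magnesium enolate of the 1,3-diketone formed by soft enolisation is C-acylated at its central carbon (Claisen-type C-acylation) to the chelated triacylmethane; the chloride has no α-hydrogen, so neither a ketene nor an epimerisation pathway exists.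

Step 6
Reactants: 10 2,2-diphenylethyl (2R)-4-acetyl-2-methyl-2-(3-methylbut-2-en-1-yl)-3,5-dioxodecanoate
Product: 11 (4S)-2-hexanoyl-3,5-dihydroxy-4-methyl-4-(3-methylbut-2-en-1-yl)cyclohexa-2,5-dien-1-one
Conditions: LiN(iPr)2 (2.3 equiv), THF, −78 °C → 0 °C; then 1 M HCl
Reagents that add atoms: none
Why: The first equivalent of LiN(iPr)2 removes the central triketone proton and the second removes a proton of the acetyl methyl group, giving a 1,3-dianion whose terminal carbon adds to the ester carbonyl on the quaternary carbon; loss of 2,2-diphenylethoxide and deprotonation of the new trione make the closure irreversible. This is a Dieckmann-type intramolecular Claisen condensation of a 1,3-dicarbonyl dianion, the reaction type by which polyketo esters are closed to acylphloroglucinol rings. The six-membered ring closes in the 6-(enolexo)-exo-trig mode. No stereocentre is formed: the quaternary centre has no α-hydrogen and is carried through unchanged, and the product stays chiral only because the hexanoyl group on C2 differentiates the two sides of the ring. The step needs deprotonation at the acetyl CH3 and not at the hexanoyl CH2, which would close an isomeric six-membered ring; the kinetic preference of a hindered amide base for methyl over methylene in dianion formation and the easier approach of a primary carbanion to the neopentyl-type ester should secure this.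

Step 7
Reactants: 12 phloroglucinol (benzene-1,3,5-triol); 13 hexanoyl chloride
Product: 14 1-(2,4,6-trihydroxyphenyl)hexan-1-one
Conditions: AlCl3, PhNO2/CH2Cl2, 0 → 50 °C; then ice/aq. HCl
Reagents that add atoms: none
Why: Friedel–Crafts acylation of the highly activated, threefold symmetric arene, in which the first acyl group deactivates the ring against a second acylation.

Step 8
Reactants: 14 1-(2,4,6-trihydroxyphenyl)hexan-1-one
Product: 15 1-(2,6-dihydroxy-4-methoxyphenyl)hexan-1-one
Conditions: Me2SO4 (1.0 equiv), K2CO3 (1.0 equiv), acetone, rt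
Reagents that add atoms: dimethyl sulfate, COS(=O)(=O)OC
Why: Williamson-type O-methylation with one equivalent of reagent should go to the 4-hydroxyl, because the two ortho hydroxyls are tied up in hydrogen bonds to the ketone and are less acidic and less nucleophilic.

Step 9
Reactants: 15 1-(2,6-dihydroxy-4-methoxyphenyl)hexan-1-one
Product: 16 1-{3-[(dimethylamino)methyl]-2,6-dihydroxy-4-methoxyphenyl}hexan-1-one
Conditions: CH2=NMe2+ I− (1.0 equiv), Et3N, CH2Cl2, 0 °C → rt
Reagents that add atoms: N,N-dimethylmethyleneiminium iodide, C=[N+](C)C.[I-]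
Why: Mannich aminomethylation (electrophilic aromatic substitution by the preformed iminium ion) at one of the two equivalent free ring positions, each ortho and para to oxygen donors.

Step 10
Reactants: 11 (4S)-2-hexanoyl-3,5-dihydroxy-4-methyl-4-(3-methylbut-2-en-1-yl)cyclohexa-2,5-dien-1-one; 16 1-{3-[(dimethylamino)methyl]-2,6-dihydroxy-4-methoxyphenyl}hexan-1-one
Product: 18 CNP0108719.1, via ortho-quinone methide 17 (not isolated)
Conditions: 1,4-dioxane, 90 °C
Reagents that add atoms: none
Why: Thermal loss of dimethylamine from the ortho-hydroxybenzylamine gives the ortho-quinone methide, which the strongly nucleophilic C6 of the enolised trione 11 (its only free carbon between two carbonyls) should trap by Michael addition with rearomatisation; the quaternary stereocentre is not involved.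

Compound list
1 | 2,2,5-trimethyl-1,3-dioxane-4,6-dione | CC1C(=O)OC(C)(C)OC1=O | starting material
2 | 3-(tert-butoxy)-2-methyl-3-oxopropanoic acid (racemic, labile α-centre) | CC(C(=O)O)C(=O)OC(C)(C)C | intermediate
3 | 2,2-diphenylethanol | OCC(c1ccccc1)c1ccccc1 | starting material
4 | 1-tert-butyl 3-(2,2-diphenylethyl) 2-methylpropanedioate (racemic) | CC(C(=O)OCC(c1ccccc1)c1ccccc1)C(=O)OC(C)(C)C | intermediate
5 | 1-bromo-3-methylbut-2-ene (prenyl bromide) | CC(C)=CCBr | starting material
6 | 1-tert-butyl 3-(2,2-diphenylethyl) (2S)-2-methyl-2-(3-methylbut-2-en-1-yl)propanedioate | CC(C)(C)OC(=O)[C@@](C)(CC=C(C)C)C(=O)OCC(c1ccccc1)c1ccccc1 | intermediate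
7 | (2R)-2-[(2,2-diphenylethoxy)carbonyl]-2,5-dimethylhex-4-enoic acid | OC(=O)[C@@](C)(CC=C(C)C)C(=O)OCC(c1ccccc1)c1ccccc1 | intermediate
8 | nonane-2,4-dione | CCCCCC(=O)CC(C)=O | starting material
9 | 2,2-diphenylethyl (2S)-2-(chlorocarbonyl)-2,5-dimethylhex-4-enoate | ClC(=O)[C@@](C)(CC=C(C)C)C(=O)OCC(c1ccccc1)c1ccccc1 | intermediate
10 | 2,2-diphenylethyl (2R)-4-acetyl-2-methyl-2-(3-methylbut-2-en-1-yl)-3,5-dioxodecanoate | CCCCCC(=O)C(C(C)=O)C(=O)[C@@](C)(CC=C(C)C)C(=O)OCC(c1ccccc1)c1ccccc1 | intermediate
11 | (4S)-2-hexanoyl-3,5-dihydroxy-4-methyl-4-(3-methylbut-2-en-1-yl)cyclohexa-2,5-dien-1-one | CCCCCC(=O)C1=C(O)[C@@](C)(CC=C(C)C)C(O)=CC1=O | intermediate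
12 | phloroglucinol (benzene-1,3,5-triol) | Oc1cc(O)cc(O)c1 | starting material
13 | hexanoyl chloride | CCCCCC(Cl)=O | starting material
14 | 1-(2,4,6-trihydroxyphenyl)hexan-1-one | CCCCCC(=O)c1c(O)cc(O)cc1O | intermediate
15 | 1-(2,6-dihydroxy-4-methoxyphenyl)hexan-1-one | CCCCCC(=O)c1c(O)cc(OC)cc1O | intermediate
16 | 1-{3-[(dimethylamino)methyl]-2,6-dihydroxy-4-methoxyphenyl}hexan-1-one | CCCCCC(=O)c1c(O)cc(OC)c(CN(C)C)c1O | intermediate
17 | 2-hexanoyl-3-hydroxy-5-methoxy-6-methylidenecyclohexa-2,4-dien-1-one | CCCCCC(=O)C1=C(O)C=C(OC)C(=C)C1=O | intermediate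
18 | CNP0108719.1, (4S)-2-hexanoyl-6-[(3-hexanoyl-2,4-dihydroxy-6-methoxyphenyl)methyl]-3,5-dihydroxy-4-methyl-4-(3-methylbut-2-en-1-yl)cyclohexa-2,5-dien-1-one | CCCCCC(=O)C1=C(O)[C@@](C)(CC=C(C)C)C(O)=C(Cc2c(OC)cc(O)c(C(=O)CCCCC)c2O)C1=O | target

Total step count: 10. Longest linear sequence: 7 steps (steps 1–6, then step 10).

Steps most likely to fail

Step 6. Deprotonation at the hexanoyl methylene may compete with deprotonation at the acetyl methyl group and close the regioisomeric ring, and attack at the hindered ester may be slow enough for O-cyclisation to an enol lactone to intervene. The fallback replaces kinetic selection by an activating group; it sets out from 7, through its acid chloride 9, and returns at 11. The dianion of tert-butyl acetoacetate (NaH, then n-BuLi, THF, 0 °C) would be acylated with methyl hexanoate to tert-butyl 3,5-dioxodecanoate F1. C-acylation of F1 at C4 with 9 (MgCl2, pyridine) would give 1-tert-butyl 7-(2,2-diphenylethyl) (6R)-4-hexanoyl-6-methyl-6-(3-methylbut-2-en-1-yl)-3,5-dioxoheptanedioate F2, in which the carbon that becomes C6 is a β-keto ester methylene and far more acidic than the hexanoyl CH2. NaH in THF should then close the same C5–C6 bond to tert-butyl (3R)-5-hexanoyl-2,4-dihydroxy-3-methyl-3-(3-methylbut-2-en-1-yl)-6-oxocyclohexa-1,4-diene-1-carboxylate F3. TMSOTf/2,6-lutidine followed by aqueous work-up should remove the tert-butyl ester with decarboxylation to 11.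

Step 5. O-acylation may win over C-acylation with the sluggish α-quaternary acid chloride, and the crowded triacylmethane may lose an acyl group on work-up. The fallback changes the order in which the acyl groups are joined; it sets out from 9 and returns at 10. The kinetic lithium enolate of heptan-2-one (LiN(iPr)2, THF, −78 °C, two equivalents of enolate) would be acylated by 9 to the β-diketone 2,2-diphenylethyl (2R)-2-methyl-2-(3-methylbut-2-en-1-yl)-3,5-dioxodecanoate F4. The small acetyl group would then be placed on its central carbon (acetyl chloride, MgCl2, pyridine) to give 10.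

Step 10. The quinone methide may oligomerise with its own precursor or be trapped by the prenyl alkene in a hetero-Diels–Alder reaction, and prolonged heating may move the hexanoyl group across the trione, which erodes the configuration. The fallback reverses the polarity of the coupling; it sets out from 11 and 15 and returns at 18. Compound 11 would be aminomethylated at C6 (CH2=NMe2+ I−, Et3N, CH2Cl2) to the Mannich base (4S)-6-[(dimethylamino)methyl]-2-hexanoyl-3,5-dihydroxy-4-methyl-4-(3-methylbut-2-en-1-yl)cyclohexa-2,5-dien-1-one F5. On gentle warming with an excess of 15, F5 should lose dimethylamine to the methylidene trione (4R)-2-hexanoyl-3-hydroxy-4-methyl-6-methylidene-4-(3-methylbut-2-en-1-yl)cyclohex-2-ene-1,5-dione F6, which the arene should trap at its position between the hydroxyl and the methoxy group in a Friedel–Crafts-type conjugate addition.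

Further compounds
F1 | step 6 | tert-butyl 3,5-dioxodecanoate | CCCCCC(=O)CC(=O)CC(=O)OC(C)(C)C
F2 | step 6 | 1-tert-butyl 7-(2,2-diphenylethyl) (6R)-4-hexanoyl-6-methyl-6-(3-methylbut-2-en-1-yl)-3,5-dioxoheptanedioate | CC(C)(C)OC(=O)CC(=O)C(C(=O)CCCCC)C(=O)[C@@](C)(CC=C(C)C)C(=O)OCC(c1ccccc1)c1ccccc1
F3 | step 6 | tert-butyl (3R)-5-hexanoyl-2,4-dihydroxy-3-methyl-3-(3-methylbut-2-en-1-yl)-6-oxocyclohexa-1,4-diene-1-carboxylate | CCCCCC(=O)C1=C(O)[C@@](C)(CC=C(C)C)C(O)=C(C(=O)OC(C)(C)C)C1=O
F4 | step 5 | 2,2-diphenylethyl (2R)-2-methyl-2-(3-methylbut-2-en-1-yl)-3,5-dioxodecanoate | CCCCCC(=O)CC(=O)[C@@](C)(CC=C(C)C)C(=O)OCC(c1ccccc1)c1ccccc1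
F5 | step 10 | (4S)-6-[(dimethylamino)methyl]-2-hexanoyl-3,5-dihydroxy-4-methyl-4-(3-methylbut-2-en-1-yl)cyclohexa-2,5-dien-1-one | CCCCCC(=O)C1=C(O)[C@@](C)(CC=C(C)C)C(O)=C(CN(C)C)C1=O
F6 | step 10 | (4R)-2-hexanoyl-3-hydroxy-4-methyl-6-methylidene-4-(3-methylbut-2-en-1-yl)cyclohex-2-ene-1,5-dione | CCCCCC(=O)C1=C(O)[C@@](C)(CC=C(C)C)C(=O)C(=C)C1=O
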